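The product is counted in percent of the substrate charged, so you want one number that turns a charge into a ceiling on that percentage.

the same everywhere: partner 12.1 mM
- maple: substrate 3.1 mM; temperature −10 °C; run made earlier
- birch: substrate 25 mM; temperature 5 °C; run made earlier
- eta: substrate 15 mM; temperature 5 °C; time 6.0 h
- theta: substrate 11 mM; temperature 5 °C; time 6.0 h
- epsilon: substrate 40 mM; temperature 5 °C; time 6.0 h
- zeta: substrate 6.0 mM; temperature 5 °C; time 6.0 h

| run | time / h | product / % |
|---|---|---|
| maple | 1.33 | 1.2 |
| maple | 3.00 | 4.5 |
| maple | 4.00 | 7.8 |
| maple | 5.00 | 11.3 |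
| maple | 6.00 | 16.2 |
| maple | 8.00 | 25.3 |
| birch | 0.250 | 0 |
| birch | 0.667 | 5.6 |
| birch | 1.33 | 17.7 |
| birch | 2.00 | 28.2 |
| birch | 2.50 | 34.6 |
| birch | 3.00 | 38.7 |
| birch | 4.00 | 45.1 |

(scatter of a reading: 0.5 percentage points)



1. all flasks from highest to lowest amount of product, in percent of the substrate charged, at 6.0 h (eta / theta / epsilon / zeta)
2. the amount of product, in percent of the substrate charged of the flask you put first, at 6.0 h
3. the amount of product, in percent of the substrate charged of the flask you put last, at 6.0 h

1. Fold the charges into the equivalents E, the partner charged per substrate charged. For epsilon, E = c(partner)/c(substrate) = 12.1 mM/40 mM = 0.302.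

2. In words: if one partner makes one product, then E below one is the largest share of the substrate that can become product, and partner is the limiting reagent.

3. Try it on birch, where E is 0.484. Its gain shrinks from 11 percentage points between 2.00 h and 3.00 h to 6.4 points in the next hour, and its last reading is 45.1%. I read that as a run closing on its ceiling.

4. Read off the flasks: E is 2.02 for zeta, 1.10 for theta and 0.807 for eta. So I put them in that order, with epsilon last, near 30.2%.

5. Was one number enough? No. Maple has E of 3.90, yet at −10 °C it reads 25.3% after 8.00 h. E gives a ceiling, not a speed. Zeta and theta share the ceiling of the whole charge, so that ceiling does not part them; I commit to zeta first on its larger E, below that ceiling, without a figure.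

The forecast gave zeta > theta > eta > epsilon, with 94% and 29%, on the ground that “Percent yield falls as substrate loading rises”.

The flask gives zeta > theta > eta > epsilon, with 80.9% for zeta, not 94%, and 30.2% for epsilon, whose E was 0.302.

    partner → second intermediate (k = 6.50 × 10⁻⁴ /s, Ea = 90.0 kJ/mol)
    open intermediate + second intermediate → product (k = 0.0380 /M/s, Ea = 39.0 kJ/mol)
    substrate → open intermediate (k = 9.40 × 10⁻⁵ /s, Ea = 78.0 kJ/mol)
    (constants at 5 °C)

At 6.00 h zeta still held 13.1% substrate and 6.01% open intermediate beside its product, and at 60.0 h its product stands at 100%. The same flask as epsilon with 160 mM of substrate has E of 0.0756, and at 6.00 h its product is 7.56%.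

(Readings and results come from a simulation for an exercise; scatter was added.)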